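## Analysis of the target

- The target is a linear trimer of three fully substituted benzene rings. The central ring (ring A) is an acylphloroglucinol: C1 carries the (R)-2-methylbutanoyl group, C2, C4 and C6 carry hydroxyls, and C3 and C5 each carry a CH2 bridge to one of two identical side rings (ring B and ring B′).
- Each side ring is hexasubstituted: C1′ holds the bridge, C2′ and C6′ are hydroxyls, C3′ is methyl, C4′ is methoxy and C5′ is acetyl. The O-methyl group therefore sits on the most crowded oxygen, between the methyl and the acetyl group.
- The only stereocenter is C2 of the acyl chain, (R), α to an aryl ketone. It has no partner to relate to, so it is bought in and must be kept away from enolizing conditions.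
- The sensitive groups are seven phenols (air-sensitive in base), three chelated aryl ketones, and the two diarylmethane bridges. In this compound class the bridges can reopen through quinone methides under hot acid or base and scramble.
- The rings are easy; the two A–CH2–B bonds are the difficulty. Ring A has two nucleophilic carbons, and any free phenol next to a benzylic leaving group can ionize it, so a plain one-carbon condensation is expected to drift to homodimers, chains and xanthenes.
- The strategy rests on this feature: C3 and C5 are the only unsubstituted carbons of ring A, and each lies ortho to two ring A hydroxyls (O2/O4 and O4/O6). A sulfur atom bound to one of these oxygens and carrying the side-ring benzylic carbon places that carbon in a five-atom array C–S–O–C–C with C3 or C5, which is the geometry of a [2,3]-sigmatropic shift.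

## Retrosynthetic reasoning

**From 18 back to 16.** The last two operations make no C–C bond. The four side-ring phenols of 18 are uncovered from the tetraacetate 17, and the two bridge CH2 groups of 17 come from the bis(methylsulfanyl) compound 16 by exchanging each C–S bond for C–H. Sulfur is removed while the side-ring oxygens are still acylated, because a free phenol ortho to a carbon that bears a leaving group would expel it and open the way to bridge scrambling.

**From 16 to 4 and two equivalents of 12.** The bonds cut are ring A C3–C(bridge) and C5–C(bridge). They are cut there, and not between the bridge and the side ring, for two reasons: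
- Ring A has three hydroxyls and two free ortho carbons, so an oxygen can serve twice as a temporary point of attachment.
- The side ring has a single free carbon, which is better functionalized once, early, on a small molecule.

What is gained: 4 brings the stereocenter and 12 brings a complete side ring. The carbon that is delivered is already bonded to ring B and reaches ring A through a ring A oxygen, so the A–C–B connectivity is enforced. The product stops at the thioether level, which guards against over-alkylation. The forward reaction has to bind the activated sulfur of 12 to a ring A oxygen, remove a benzylic proton, let the ylide shift to C3, and repeat at C5.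

**From 12 to 9.** The sulfoxide 12 comes from the sulfide 11 by oxidation at sulfur, and 11 from the diphenol 10 by acetylation. The bond between the side ring and its benzylic carbon is then cut, which leads to the ketone 9. The ring carbon between the two hydroxyls of 9 is its only unsubstituted position, so a one-carbon electrophile has a single site, and a thiol captures the resulting benzylic electrophile.

**From 9 to 5.** The O–CH3 bond of 9 lies on the oxygen that is least reactive (chelated and flanked on both sides), so it cannot be addressed directly. The other two oxygens are therefore capped first (7), the remaining one is methylated (8), and the caps are removed (9). The triol 6 comes from 2-methylphloroglucinol 5 by cutting the acetyl–ring bond; the two free carbons of 5 are equivalent, so no regiochemistry arises there.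

**From 4 to 1 and 3.** The acyl–ring A bond is cut. Phloroglucinol 3 is threefold symmetric, so acylation with the acid chloride 2, made from the (R)-acid 1, has only one outcome and brings in the stereocenter unchanged.

## Alternatives that were turned down

**Alternative 1:** The side rings are grown on ring A instead of being brought in.
- **Disconnection:** in each side ring the C1′–C2′, C2′–C3′ and C5′–C6′ bonds are removed. This leads to a central ring that already carries both bridge carbons as propargylic arms ending in triisopropylsiloxyalkynes (A1) and to two equivalents of the cyclobutenone A2.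
- **Forward key step:** heating opens A2 to a vinylketene, which adds to each siloxyalkyne, reopens and closes by 6π-electrocyclization to the side-ring phenol, giving A3 (ketene–ynol ether benzannulation).
- **For it:** the bridges exist before the side rings do, so no cross-coupling selectivity is needed. The positions of the C3′ methyl and C4′ methoxy follow from A2 by construction. On this regiochemical point it is stronger than the chosen route, which must tell two ortho hydroxyls apart in step 4.
- **Against it:** A1 is a demanding substrate, a fully substituted benzene with two labile siloxyalkynes, three benzyl ethers and the ketone masked as a silyl-protected carbinol. The mask adds an uncontrolled carbinol center and a later oxidation next to the (R) center. The cascade must run twice on one molecule. A3 has no acetyl group at C5′, so two acylations on a trimer with seven oxygens, desilylations, an oxidation and a hydrogenolysis still separate A3 from 18.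
- **Comparison:** the chosen route offers complete side rings made on a small ketone and only two functional-group steps after the key bond formation.

**Alternative 2:** The C-methyl groups are added last.
- **Disconnection:** the C3′–CH3 bond of each side ring. The trimer without these methyl groups, A4, would be assembled from 4 and two equivalents of the purchasable ketone A5 with a one-carbon linker.
- **Forward key step:** double aminomethylation of A4 with the iminium salt A6 at C3′, the only unsubstituted aromatic carbon left in each side ring, to give A7. Reductive loss of the amine would then leave the methyl groups.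
- **For it:** A5 is bought with the O-methyl group on the correct oxygen, so the three steps that the chosen route spends on this (steps 4 to 6) fall away. The site of the key step is unambiguous. In side-ring step economy it is clearly stronger.
- **Against it:** the key step adds two spectator carbons and leaves the real problem, the two A–CH2–B bonds, to a statistical condensation. In that condensation 4 has two nucleophilic carbons and A5 has two (the later C1′ and C3′), so homodimers and chains are expected beside A4. The C–N bonds of A7 are reduced only after ionization assisted by the neighbouring phenol, and the two existing bridges are benzylic carbons of the same kind, so the conditions that remove nitrogen also threaten the skeleton.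
- **Comparison:** the chosen route is longer in the side ring but places its risk in a step that builds the skeleton with the connectivity enforced.

**Alternative 3:** Ring A is made last.
- **Disconnection:** ring A at C1–C2. The precursor is the 4-hydroxy-2-pyrone A8, which carries both side arms (as benzyl ethers, without acetyl groups) at pyrone C3 and C5 and the (R)-3-methyl-2-oxopentyl chain at C6.
- **Forward key step:** A9 in methanol opens the lactone to a magnesium-chelated triketo ester. Its methylene between two ketones attacks the ester carbonyl (Claisen-type cyclization) and closes ring A as A10.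
- **For it:** ring A is formed fully substituted, so site selectivity on ring A never arises. The conditions are mild. The competing aldol mode of folding cannot aromatize, because the carbon that would have to attack already bears a side arm.
- **Against it:** A8 is about as complex as the core of the target and needs its own multistep synthesis. The stereocenter sits α to a ketone inside a 1,3-dicarbonyl system held as its enolate in methoxide for the whole cyclization. The Claisen step must attack an α-branched, hindered ester. A10 still needs two nuclear acetylations in the presence of three free ring A phenols and the removal of four benzyl ethers.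
- **Comparison:** the chosen route keeps the stereocenter away from alkoxide until the final cold methanolysis and needs two steps after the key step. It gives up the built-in certainty about ring A substitution and relies instead on C3 and C5 being the only free positions.

Key step: step 10

Remark: 12 is used as the racemate at sulfur, and 16 is carried on as a mixture of diastereomers at the two bridge carbons. Both stereo-elements vanish in steps 10 and 11, so the SMILES leave them unspecified.

## Route

Step 1
Reactants: 1 (R)-2-methylbutanoic acid
Product: 2 (R)-2-methylbutanoyl chloride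
Conditions: (COCl)2, DMF (cat.), CH2Cl2, 0 °C→rt; concentrated and used crude
Reagents that add atoms: oxalyl chloride, O=C(Cl)C(=O)Cl
Why: Acyl chloride formation through the catalytic chloroiminium species (nucleophilic acyl substitution). No base is present and the α-carbon bears only alkyl groups, so ketene formation and loss of configuration are not expected.

Step 2
Reactants: 2 (R)-2-methylbutanoyl chloride; 3 phloroglucinol
Product: 4 (2R)-2-methyl-1-(2,4,6-trihydroxyphenyl)butan-1-one
Conditions: AlCl3 (3.5 equiv), PhNO2/CH2Cl2, 0 °C→rt; aq. HCl
Reagents that add atoms: none
Why: Friedel–Crafts C-acylation of the symmetric triphenol, so only one regioisomer is possible. The first acyl group deactivates the ring against a second acylation, and the low temperature limits enolization of the aluminium-bound ketone, so the (R) center should be carried through.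

Step 3
Reactants: 5 2-methylphloroglucinol (2-methylbenzene-1,3,5-triol)
Product: 6 1-(2,4,6-trihydroxy-3-methylphenyl)ethanone
Conditions: AcCl (1.05 equiv), AlCl3 (3 equiv), PhNO2/CH2Cl2, 0 °C→rt; aq. HCl
Reagents that add atoms: acetyl chloride, CC(=O)Cl
Why: Friedel–Crafts acetylation at one of the two equivalent free ring carbons of 5. The chelated, deactivated product resists diacylation.

Step 4
Reactants: 6 1-(2,4,6-trihydroxy-3-methylphenyl)ethanone
Product: 7 1-[2-hydroxy-4,6-bis(methoxymethoxy)-3-methylphenyl]ethanone
Conditions: MOMCl (2.2 equiv), iPr2NEt (2.5 equiv), CH2Cl2, 0 °C→rt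
Reagents that add atoms: chloromethyl methyl ether, COCCl
Why: Selective O-alkylation (acetal formation) with a hard electrophile. The 4-OH, para to the ketone and most acidic, should react first, then the 6-OH, which has only hydrogen on its other side. The 2-OH, flanked by methyl and acetyl and held in the stronger hydrogen bond to the carbonyl, should remain free.

Step 5
Reactants: 7 1-[2-hydroxy-4,6-bis(methoxymethoxy)-3-methylphenyl]ethanone
Product: 8 1-[2-methoxy-4,6-bis(methoxymethoxy)-3-methylphenyl]ethanone
Conditions: MeI (excess), K2CO3, DMF, 40 °C
Reagents that add atoms: iodomethane, CI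
Why: Williamson O-methylation of the only remaining phenol. The chelated hydroxyl needs mildly forcing carbonate conditions, to which the acetals and the ketone are inert.

Step 6
Reactants: 8 1-[2-methoxy-4,6-bis(methoxymethoxy)-3-methylphenyl]ethanone
Product: 9 1-(4,6-dihydroxy-2-methoxy-3-methylphenyl)ethanone
Conditions: HCl (3 M aq.), MeOH, 50 °C
Reagents that add atoms: none
Why: Acid-catalyzed acetal exchange removes both methoxymethyl groups while the aryl methyl ether and the ketone stay. The large excess of methanol traps the oxocarbenium ion and keeps it away from the nucleophilic free ring carbon.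

Step 7
Reactants: 9 1-(4,6-dihydroxy-2-methoxy-3-methylphenyl)ethanone
Product: 10 1-{2,4-dihydroxy-6-methoxy-5-methyl-3-[(methylsulfanyl)methyl]phenyl}ethanone
Conditions: CH2O (37% aq., 1.5 equiv), MeSH (excess), Et3N (cat.), EtOH, sealed vessel, 0 °C→40 °C
Reagents that add atoms: formaldehyde, C=O; methanethiol, CS
Why: Three-component thiomethylation of a phenol (Mannich-type): hydroxymethylation at the only free ring carbon, which is activated by both flanking hydroxyls, then loss of water and capture of the benzylic electrophile by the thiol. The excess of thiol is meant to outrun capture by a second molecule of 9.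

Step 8
Reactants: 10 1-{2,4-dihydroxy-6-methoxy-5-methyl-3-[(methylsulfanyl)methyl]phenyl}ethanone
Product: 11 4-acetyl-5-methoxy-6-methyl-2-[(methylsulfanyl)methyl]-1,3-phenylene diacetate
Conditions: Ac2O, pyridine, DMAP (cat.), CH2Cl2, 0 °C→rt
Reagents that add atoms: acetic anhydride, CC(=O)OC(C)=O
Why: DMAP-catalyzed O-acetylation of both hindered phenols; the sulfide is inert. Acetylation comes before the oxidation because an anhydride would trigger Pummerer chemistry on a sulfoxide.

Step 9
Reactants: 11 4-acetyl-5-methoxy-6-methyl-2-[(methylsulfanyl)methyl]-1,3-phenylene diacetate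
Product: 12 4-acetyl-5-methoxy-6-methyl-2-[(methylsulfinyl)methyl]-1,3-phenylene diacetate (racemic at sulfur)
Conditions: mCPBA (1.0 equiv), CH2Cl2, −78 °C
Reagents that add atoms: 3-chloroperoxybenzoic acid, OOC(=O)c1cccc(Cl)c1
Why: Chemoselective oxidation of the sulfide to the sulfoxide. With one equivalent of peracid at low temperature it is far faster than sulfone formation or Baeyer–Villiger oxidation of the aryl ketone, and the aryl acetates survive the anhydrous conditions.

Step 10
Reactants: 4 (2R)-2-methyl-1-(2,4,6-trihydroxyphenyl)butan-1-one; 12 4-acetyl-5-methoxy-6-methyl-2-[(methylsulfinyl)methyl]-1,3-phenylene diacetate (2.5 equiv)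
Product: 16 (2R)-1-{3,5-bis[(3-acetyl-2,6-diacetoxy-4-methoxy-5-methylphenyl)(methylsulfanyl)methyl]-2,4,6-trihydroxyphenyl}-2-methylbutan-1-one (diastereomer mixture at the two bridge carbons), via triflyloxysulfonium triflate 13 (not isolated), via aryloxysulfonium triflate 14 (not isolated), via mono-alkylated phenol 15 (not isolated)
Conditions: 12, Tf2O (2.4 equiv), CH2Cl2, −78 °C (preactivation); then 4 in MeCN, −78→−40 °C; then iPr2NEt (6 equiv), −78→0 °C
Reagents that add atoms: none
Why: Proposed new method: Tf2O turns the sulfoxide 12 into the S-triflyloxysulfonium salt 13, a ring A hydroxyl of 4 (drawn at O4, the one not chelated to the ketone) displaces triflate at sulfur to give the aryloxysulfonium salt 14, and iPr2NEt removes a benzylic proton to form the sulfur ylide. The ylide carbon then bonds to the ortho carbon C3 through a five-membered C–S–O–C–C transition state while the S–O bond breaks ([2,3]-sigmatropic shift), the cyclohexadienone so formed tautomerizes to the phenol 15, and the same sequence on 15 with a second 13 at C5 gives 16. The closest known reaction type is the Gassman ortho-alkylation of phenols through aryloxysulfonium ylides, which is established for ylides made from simple dialkyl sulfides and sulfoxides; the transfer of a fully substituted benzylic carbon from a benzyl methyl sulfoxide, twice, onto an acylphloroglucinol has not been shown. No ring is closed in this step. The two bridge carbons become stereocenters without any controlling element, so 16 is expected as a mixture of diastereomers, which is of no consequence because both carbons become CH2 in step 11, and the (R) center is remote from the reacting sites and is not enolized by a hindered amine at low temperature. The step needs ylide formation at the benzylic carbon and not at S-methyl, which the acceptor-substituted side ring secures by making the benzylic protons the more acidic ones, and it needs bonding at C3 and C5 and not at C1, which follows because C3 and C5 are the only unsubstituted ortho carbons and a shift to the acyl-bearing C1 would give a crowded dienone that cannot aromatize. The acetates keep the side-ring oxygens from competing for sulfur and make the benzylic carbon too electron-poor to ionize, and preactivation of 12 before 4 is added keeps Tf2O away from the ring A phenols. If base-induced Pummerer elimination of 13 runs ahead of O-capture, the resulting thionium ion is attacked by C3 and C5 of ring A directly and gives the same 15 and 16, so both channels converge.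

Step 11
Reactants: 16 (2R)-1-{3,5-bis[(3-acetyl-2,6-diacetoxy-4-methoxy-5-methylphenyl)(methylsulfanyl)methyl]-2,4,6-trihydroxyphenyl}-2-methylbutan-1-one
Product: 17 (2R)-1-{3,5-bis[(3-acetyl-2,6-diacetoxy-4-methoxy-5-methylphenyl)methyl]-2,4,6-trihydroxyphenyl}-2-methylbutan-1-one
Conditions: Bu3SnH (5 equiv), AIBN (cat., in portions), toluene, 100 °C
Reagents that add atoms: none
Why: Radical chain desulfurization: the stannyl radical attacks sulfur, releases the doubly benzylic diarylmethyl radical, and this abstracts hydrogen from Bu3SnH. Acetates, aryl ketones and the remote stereocenter are not affected, and the step is run while the side-ring oxygens are still acylated so that no phenol can expel the thiolate.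

Step 12
Reactants: 17 (2R)-1-{3,5-bis[(3-acetyl-2,6-diacetoxy-4-methoxy-5-methylphenyl)methyl]-2,4,6-trihydroxyphenyl}-2-methylbutan-1-one
Product: 18 (2R)-1-{3,5-bis[(3-acetyl-2,6-dihydroxy-4-methoxy-5-methylphenyl)methyl]-2,4,6-trihydroxyphenyl}-2-methylbutan-1-one (CNP0201397.1)
Conditions: K2CO3 (0.2 equiv), MeOH (degassed, Ar), 0 °C→rt; then dilute HCl to pH 4
Reagents that add atoms: none
Why: Base-catalyzed transesterification of the four aryl acetates to methyl acetate. Under these conditions ring A is present as a phenoxide, which lowers the acidity of the α-hydrogen of the ketone, and the cold, oxygen-free medium is chosen to avoid epimerization, phenol oxidation and bridge scrambling.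

## Compound list

1 | (R)-2-methylbutanoic acid | CC[C@@H](C)C(=O)O | starting material
2 | (R)-2-methylbutanoyl chloride | CC[C@@H](C)C(=O)Cl | intermediate
3 | phloroglucinol (benzene-1,3,5-triol) | Oc1cc(O)cc(O)c1 | starting material
4 | (2R)-2-methyl-1-(2,4,6-trihydroxyphenyl)butan-1-one | CC[C@@H](C)C(=O)c1c(O)cc(O)cc1O | intermediate
5 | 2-methylphloroglucinol (2-methylbenzene-1,3,5-triol) | Cc1c(O)cc(O)cc1O | starting material
6 | 1-(2,4,6-trihydroxy-3-methylphenyl)ethanone | CC(=O)c1c(O)cc(O)c(C)c1O | intermediate
7 | 1-[2-hydroxy-4,6-bis(methoxymethoxy)-3-methylphenyl]ethanone | CC(=O)c1c(O)c(C)c(OCOC)cc1OCOC | intermediate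
8 | 1-[2-methoxy-4,6-bis(methoxymethoxy)-3-methylphenyl]ethanone | CC(=O)c1c(OC)c(C)c(OCOC)cc1OCOC | intermediate
9 | 1-(4,6-dihydroxy-2-methoxy-3-methylphenyl)ethanone | CC(=O)c1c(OC)c(C)c(O)cc1O | intermediate
10 | 1-{2,4-dihydroxy-6-methoxy-5-methyl-3-[(methylsulfanyl)methyl]phenyl}ethanone | CC(=O)c1c(OC)c(C)c(O)c(CSC)c1O | intermediate
11 | 4-acetyl-5-methoxy-6-methyl-2-[(methylsulfanyl)methyl]-1,3-phenylene diacetate | CC(=O)Oc1c(CSC)c(OC(C)=O)c(C(C)=O)c(OC)c1C | intermediate
12 | 4-acetyl-5-methoxy-6-methyl-2-[(methylsulfinyl)methyl]-1,3-phenylene diacetate (racemic at sulfur) | CC(=O)Oc1c(CS(C)=O)c(OC(C)=O)c(C(C)=O)c(OC)c1C | intermediate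
13 | [(3-acetyl-2,6-diacetoxy-4-methoxy-5-methylphenyl)methyl](methyl)(trifluoromethylsulfonyloxy)sulfonium triflate | CC(=O)Oc1c(C[S+](C)OS(=O)(=O)C(F)(F)F)c(OC(C)=O)c(C(C)=O)c(OC)c1C.[O-]S(=O)(=O)C(F)(F)F | intermediate (not isolated)
14 | [(3-acetyl-2,6-diacetoxy-4-methoxy-5-methylphenyl)methyl](methyl){3,5-dihydroxy-4-[(2R)-2-methylbutanoyl]phenoxy}sulfonium triflate | CC[C@@H](C)C(=O)c1c(O)cc(O[S+](C)Cc2c(OC(C)=O)c(C)c(OC)c(C(C)=O)c2OC(C)=O)cc1O.[O-]S(=O)(=O)C(F)(F)F | intermediate (not isolated)
15 | (2R)-1-{3-[(3-acetyl-2,6-diacetoxy-4-methoxy-5-methylphenyl)(methylsulfanyl)methyl]-2,4,6-trihydroxyphenyl}-2-methylbutan-1-one | CC[C@@H](C)C(=O)c1c(O)cc(O)c(C(SC)c2c(OC(C)=O)c(C)c(OC)c(C(C)=O)c2OC(C)=O)c1O | intermediate (not isolated)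
16 | (2R)-1-{3,5-bis[(3-acetyl-2,6-diacetoxy-4-methoxy-5-methylphenyl)(methylsulfanyl)methyl]-2,4,6-trihydroxyphenyl}-2-methylbutan-1-one | CC[C@@H](C)C(=O)c1c(O)c(C(SC)c2c(OC(C)=O)c(C)c(OC)c(C(C)=O)c2OC(C)=O)c(O)c(C(SC)c2c(OC(C)=O)c(C)c(OC)c(C(C)=O)c2OC(C)=O)c1O | intermediate
17 | (2R)-1-{3,5-bis[(3-acetyl-2,6-diacetoxy-4-methoxy-5-methylphenyl)methyl]-2,4,6-trihydroxyphenyl}-2-methylbutan-1-one | CC[C@@H](C)C(=O)c1c(O)c(Cc2c(OC(C)=O)c(C)c(OC)c(C(C)=O)c2OC(C)=O)c(O)c(Cc2c(OC(C)=O)c(C)c(OC)c(C(C)=O)c2OC(C)=O)c1O | intermediate
18 | (2R)-1-{3,5-bis[(3-acetyl-2,6-dihydroxy-4-methoxy-5-methylphenyl)methyl]-2,4,6-trihydroxyphenyl}-2-methylbutan-1-one | CC[C@@H](C)C(=O)c1c(O)c(Cc2c(O)c(C)c(OC)c(C(C)=O)c2O)c(O)c(Cc2c(O)c(C)c(OC)c(C(C)=O)c2O)c1O | target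

## Step count and least certain steps

Total step count: 12. Longest linear sequence: 10 steps (steps 3 to 12, from 5). The two-step branch from 1 and 3 (steps 1 and 2) joins at step 10.

**Step 10 (key step, proposed new method).**
- **What may go wrong:** sulfenylation of ring A at carbon instead of at oxygen, because C3 and C5 of a phloroglucinol are strong carbon nucleophiles. This would fix sulfur on the ring as an arylsulfonium group from which no productive shift is available.
- **Further risks:** deprotonation at S-methyl in place of the hindered benzylic position, acyl transfer from an ortho acetate to the ylide carbon, and stalling after the first arm as ring A becomes crowded.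
- **Fallback (known chemistry):** it sets out from 9 and 4 and rejoins the route at 18. Mannich reaction of 9 with aqueous CH2O and Me2NH in EtOH at rt should give 1-{3-[(dimethylamino)methyl]-2,4-dihydroxy-6-methoxy-5-methylphenyl}ethanone F1. Heating F1 (2.2 equiv) with 4 in dioxane at about 90 °C expels the amine to give the side-ring ortho-quinone methide F2 (not isolated). Ring A captures it at C3 to give the mono-bridged compound (2R)-1-{3-[(3-acetyl-2,6-dihydroxy-4-methoxy-5-methylphenyl)methyl]-2,4,6-trihydroxyphenyl}-2-methylbutan-1-one F3 (not isolated), and then at C5 to give 18 directly. This is the usual way to build unsymmetrical methylene-bridged acylphloroglucinols. It gives up the thioether stage and the protected side rings, so bridge scrambling on prolonged heating has to be watched.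

**Step 7.**
- **What may go wrong:** self-condensation, in which the benzylic electrophile formed from 9 and CH2O is captured by a second molecule of 9 rather than by the thiol. Acylphloroglucinols with one free ring carbon are prone to this methylene-bridged dimerization.
- **Fallback:** it sets out from 9 and rejoins at 10, and it avoids CH2O altogether. Me2S and N-chlorosuccinimide in CH2Cl2 at −25 °C give S,S-dimethyl-N-succinimidosulfonium chloride F4. Compound 9 is then added and forms the aryloxydimethylsulfonium chloride F5 (not isolated; either hydroxyl of 9 serves, since both flank the free carbon). Et3N then induces ylide formation and the [2,3] shift of the Gassman ortho-methylthiomethylation to give 10.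

**Step 11.**
- **What may go wrong:** slow homolytic substitution at the sulfur of an alkyl sulfide, so that removal of the second methylsulfanyl group stays incomplete, or partial reduction of the aryl ketones on long heating with excess Bu3SnH.
- **Fallback:** it sets out from 16 and rejoins at 17. Ionic hydrogenation with Et3SiH and CF3CO2H in CH2Cl2 at 0 °C: heterolysis of each C–S bond is assisted by the ortho and para hydroxyls of ring A, and the silane transfers hydride to the resulting diarylmethyl cation, setting free the thiol.

**Step 4.**
- **What may go wrong:** insufficient discrimination between the two ortho hydroxyls of 6, so that the acetal also goes onto the oxygen next to the methyl group and the wrong oxygen is methylated in step 5.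
- **Fallback:** it sets out from 6 and rejoins at 7, and it replaces selective protection by selective deprotection. Exhaustive alkylation (NaH, MOMCl, DMF) gives 1-[2,4,6-tris(methoxymethoxy)-3-methylphenyl]ethanone F6. One equivalent of BCl3 in CH2Cl2 at −78 °C should then remove, through chelation to the ketone, the ortho acetal that is twisted out of plane between methyl and acetyl, giving 7.

**Step 2.**
- **What may go wrong:** partial loss of configuration at the α-carbon through enolization of the aluminium-bound acyl chloride or ketone, together with over-acylation.
- **Fallback:** it sets out from 1 and 3 and rejoins at 4, and it avoids Lewis acid.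
  - Compound 1 is converted into (2R)-N-methoxy-N,2-dimethylbutanamide F7 (carbonyldiimidazole, MeNH(OMe)·HCl).
  - Compound 3 is converted into 1,3,5-tris(methoxymethoxy)benzene F8 (NaH, MOMCl, DMF).
  - n-BuLi in THF at 0 °C lithiates F8 between two acetal oxygens to give 2,4,6-tris(methoxymethoxy)phenyllithium F9 (not isolated).
  - F9 adds to F7 at −78 °C to give (2R)-2-methyl-1-[2,4,6-tris(methoxymethoxy)phenyl]butan-1-one F10.
  - HCl in MeOH at rt then gives 4.

## Further compounds

F1 | step 10 | 1-{3-[(dimethylamino)methyl]-2,4-dihydroxy-6-methoxy-5-methylphenyl}ethanone | CC(=O)c1c(OC)c(C)c(O)c(CN(C)C)c1O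
F2 | step 10 | 2-acetyl-3-hydroxy-5-methoxy-6-methyl-4-methylidenecyclohexa-2,5-dien-1-one type ortho-quinone methide of the side ring (one tautomer drawn) | CC(=O)C1=C(O)C(=C)C(=O)C(C)=C1OC
F3 | step 10 | (2R)-1-{3-[(3-acetyl-2,6-dihydroxy-4-methoxy-5-methylphenyl)methyl]-2,4,6-trihydroxyphenyl}-2-methylbutan-1-one | CC[C@@H](C)C(=O)c1c(O)cc(O)c(Cc2c(O)c(C)c(OC)c(C(C)=O)c2O)c1O
F4 | step 7 | S,S-dimethyl-N-succinimidosulfonium chloride | C[S+](C)N1C(=O)CCC1=O.[Cl-]
F5 | step 7 | (4-acetyl-5-hydroxy-3-methoxy-2-methylphenoxy)dimethylsulfonium chloride | CC(=O)c1c(OC)c(C)c(O[S+](C)C)cc1O.[Cl-]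
F0 | step 11 | none | none
F6 | step 4 | 1-[2,4,6-tris(methoxymethoxy)-3-methylphenyl]ethanone | CC(=O)c1c(OCOC)c(C)c(OCOC)cc1OCOC
F7 | step 2 | (2R)-N-methoxy-N,2-dimethylbutanamide | CC[C@@H](C)C(=O)N(C)OC
F8 | step 2 | 1,3,5-tris(methoxymethoxy)benzene | COCOc1cc(OCOC)cc(OCOC)c1
F9 | step 2 | 2,4,6-tris(methoxymethoxy)phenyllithium | [Li]c1c(OCOC)cc(OCOC)cc1OCOC
F10 | step 2 | (2R)-2-methyl-1-[2,4,6-tris(methoxymethoxy)phenyl]butan-1-one | CC[C@@H](C)C(=O)c1c(OCOC)cc(OCOC)cc1OCOC
A1 | alternative 1 | tert-butyldimethylsilyl ether of (2R)-1-{2,4,6-tris(benzyloxy)-3,5-bis[3-(triisopropylsilyloxy)prop-2-yn-1-yl]phenyl}-2-methylbutan-1-ol (carbinol carbon unspecified) | CC[C@@H](C)C(O[Si](C)(C)C(C)(C)C)c1c(OCc2ccccc2)c(CC#CO[Si](C(C)C)(C(C)C)C(C)C)c(OCc2ccccc2)c(CC#CO[Si](C(C)C)(C(C)C)C(C)C)c1OCc1ccccc1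
A2 | alternative 1 | 3-methoxy-4-methylcyclobut-2-en-1-one (racemic) | COC1=CC(=O)C1C
A3 | alternative 1 | protected trimer with both side rings formed (C2′ OH, C6′ triisopropylsilyl ether, C4′ OMe, C3′ methyl, C5′ H; ring A tribenzyl ether; carbinol as tert-butyldimethylsilyl ether) | CC[C@@H](C)C(O[Si](C)(C)C(C)(C)C)c1c(OCc2ccccc2)c(Cc2c(O)c(C)c(OC)cc2O[Si](C(C)C)(C(C)C)C(C)C)c(OCc2ccccc2)c(Cc2c(O)c(C)c(OC)cc2O[Si](C(C)C)(C(C)C)C(C)C)c1OCc1ccccc1
A4 | alternative 2 | (2R)-1-{3,5-bis[(3-acetyl-2,6-dihydroxy-4-methoxyphenyl)methyl]-2,4,6-trihydroxyphenyl}-2-methylbutan-1-one | CC[C@@H](C)C(=O)c1c(O)c(Cc2c(O)cc(OC)c(C(C)=O)c2O)c(O)c(Cc2c(O)cc(OC)c(C(C)=O)c2O)c1O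
A5 | alternative 2 | 1-(2,4-dihydroxy-6-methoxyphenyl)ethanone | CC(=O)c1c(O)cc(O)cc1OC
A6 | alternative 2 | N,N-dimethylmethyleneiminium iodide (Eschenmoser's salt) | C=[N+](C)C.[I-]
A7 | alternative 2 | (2R)-1-{3,5-bis({3-acetyl-5-[(dimethylamino)methyl]-2,6-dihydroxy-4-methoxyphenyl}methyl)-2,4,6-trihydroxyphenyl}-2-methylbutan-1-one | CC[C@@H](C)C(=O)c1c(O)c(Cc2c(O)c(CN(C)C)c(OC)c(C(C)=O)c2O)c(O)c(Cc2c(O)c(CN(C)C)c(OC)c(C(C)=O)c2O)c1O
A8 | alternative 3 | 3,5-bis{[2,6-bis(benzyloxy)-4-methoxy-3-methylphenyl]methyl}-4-hydroxy-6-[(3R)-3-methyl-2-oxopentyl]-2H-pyran-2-one | CC[C@@H](C)C(=O)CC1=C(Cc2c(OCc3ccccc3)c(C)c(OC)cc2OCc2ccccc2)C(O)=C(Cc2c(OCc3ccccc3)c(C)c(OC)cc2OCc2ccccc2)C(=O)O1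
A9 | alternative 3 | magnesium methoxide, Mg(OMe)2 | [Mg+2].[O-]C.[O-]C
A10 | alternative 3 | (2R)-1-(3,5-bis{[2,6-bis(benzyloxy)-4-methoxy-3-methylphenyl]methyl}-2,4,6-trihydroxyphenyl)-2-methylbutan-1-one | CC[C@@H](C)C(=O)c1c(O)c(Cc2c(OCc3ccccc3)c(C)c(OC)cc2OCc2ccccc2)c(O)c(Cc2c(OCc3ccccc3)c(C)c(OC)cc2OCc2ccccc2)c1O
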